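Everything rests on cutting the C2–C3 bond of the dihydrobenzofuran. In the precursor C2 is the benzylic CH2 of an aryl 3,4-dimethoxybenzyl ether. Its C–H bonds are made hydridic by O1 and by ring B, and they lie 1,5 to C3, the diazo-bearing carbon attached to C3a of ring A. A chiral dirhodium carboxylate turns C3 into a carbene that inserts into one of these C–H bonds. In a single flask this forms C2–C3, closes the dihydrofuran ring, fixes C2 and, after base equilibration, sets C3 trans. Ring A of the diazo ester already carries the C7 methoxy group and the finished (E)-acrylate chain at C5, so one double ester reduction completes the target.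

Key step: step 5

Assumption: by analogy with simpler 2-(benzyloxy)phenyl diazoacetates, phthalimido carboxylate catalysts built from (S)-amino acids are taken to lead to the 2R series, so the R-configured catalyst is specified for 2S. The sense should be confirmed on a test run (chiral HPLC, CD), and the equally available antipode is used if it proves opposite.

Remark on stereodescriptors: the target is trans and (2S,3R). The diester before it has the same spatial arrangement but is (2S,3S), because CO2Et outranks C2 at C3 whereas CH2OH does not.

Remark on the access to the precursor: the acetate arm is attached by cross-coupling to a 5-iodovanillin core whose phenol is already etherified. A ferulate ring deactivated by its acrylate is a poor partner for electrophilic substitution. A free 2-hydroxyphenylacetate would also lactonise to a benzofuranone.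

Step 1
Reactants: 1 5-iodovanillin (4-hydroxy-3-iodo-5-methoxybenzaldehyde); 2 3,4-dimethoxybenzyl chloride
Product: 3 4-[(3,4-dimethoxybenzyl)oxy]-3-iodo-5-methoxybenzaldehyde
Conditions: K2CO3 (1.5 equiv), DMF, 50 °C
Reagents that add atoms: none
Why: Williamson ether synthesis, in which the phenol of 1, acidified by the para formyl group and the ortho iodine, is fully ionised by K2CO3 and its phenoxide displaces chloride from the highly reactive benzylic chloride 2 by SN2 without touching the aldehyde or the C–I bond.

Step 2
Reactants: 3 4-[(3,4-dimethoxybenzyl)oxy]-3-iodo-5-methoxybenzaldehyde; 4 methyl (triphenylphosphoranylidene)acetate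
Product: 5 methyl (E)-3-{4-[(3,4-dimethoxybenzyl)oxy]-3-iodo-5-methoxyphenyl}acrylate
Conditions: toluene, 80 °C; crystallisation
Reagents that add atoms: none
Why: Wittig olefination, in which the ester-stabilised ylide 4 adds reversibly to the unhindered aromatic aldehyde so that the favoured trans-oxaphosphetane collapses to the E-cinnamate, and any trace of Z isomer should be lost when 5 is crystallised.

Step 3
Reactants: 5 methyl (E)-3-{4-[(3,4-dimethoxybenzyl)oxy]-3-iodo-5-methoxyphenyl}acrylate; 6 (2-ethoxy-2-oxoethyl)zinc bromide, BrZnCH2CO2Et (commercial solution)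
Product: 7 ethyl 2-{2-[(3,4-dimethoxybenzyl)oxy]-3-methoxy-5-[(E)-3-methoxy-3-oxoprop-1-enyl]phenyl}acetate
Conditions: 6 (1.5 equiv), Pd2(dba)3 (1.5 mol %), XPhos (6 mol %), THF, rt → 45 °C
Reagents that add atoms: none
Why: Negishi-type cross-coupling of a Reformatsky reagent (neutral α-arylation of an ester), in which zerovalent palladium inserts into the C–I bond, the zinc enolate transmetalates and the bulky biaryl phosphine drives C–C reductive elimination, while the weakly basic, weakly nucleophilic zinc reagent leaves both esters, the cinnamate double bond and the benzylic ether alone.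

Step 4
Reactants: 7 ethyl 2-{2-[(3,4-dimethoxybenzyl)oxy]-3-methoxy-5-[(E)-3-methoxy-3-oxoprop-1-enyl]phenyl}acetate
Product: 8 ethyl 2-diazo-2-{2-[(3,4-dimethoxybenzyl)oxy]-3-methoxy-5-[(E)-3-methoxy-3-oxoprop-1-enyl]phenyl}acetate
Conditions: p-ABSA (1.3 equiv), DBU (1.5 equiv), MeCN, 0 °C → rt, dark; 8 kept cold and used promptly
Reagents that add atoms: 4-acetamidobenzenesulfonyl azide (p-ABSA), CC(=O)Nc1ccc(cc1)S(=O)(=O)N=[N+]=[N-]
Why: Regitz diazo transfer, in which DBU reversibly deprotonates the arylacetate CH2 (the only acidic C–H of 7), the enolate attacks the terminal nitrogen of the sulfonyl azide and the triazene adduct collapses to the diazo ester and the sulfonamide.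

Step 5
Reactants: 8 ethyl 2-diazo-2-{2-[(3,4-dimethoxybenzyl)oxy]-3-methoxy-5-[(E)-3-methoxy-3-oxoprop-1-enyl]phenyl}acetate
Product: 10 ethyl (2S,3S)-2-(3,4-dimethoxyphenyl)-7-methoxy-5-[(E)-3-methoxy-3-oxoprop-1-enyl]-2,3-dihydrobenzofuran-3-carboxylate, via cis-(2S,3R) ester 9 (not isolated)
Conditions: Rh2(R-PTTL)4 (dirhodium tetrakis[N-phthaloyl-(R)-tert-leucinate], 1 mol %), toluene (0.01 M), −60 °C, slow addition of 8; then DBU (0.3 equiv), 0 °C → rt, same flask; filtration through SiO2
Reagents that add atoms: none
Why: Rh2(R-PTTL)4, a dimer of divalent rhodium, is attacked by the diazo carbon of 8, N2 leaves, and the electrophilic donor/acceptor carbene at C3 takes up one C2–H bond through a concerted, asynchronous three-centre transition state in which the developing positive charge at C2 is carried by O1 and by the para methoxy group of ring B. The closest known reaction type is the enantioselective intramolecular C–H insertion of 2-(benzyloxy)phenyl diazoacetates with chiral dirhodium tetracarboxylates, which gives cis-2-aryl-2,3-dihydrobenzofuran-3-carboxylates, and the phthalimido tert-leucinate ligand is chosen because it is established for benzylic CH2 groups in toluene, whereas arylsulfonylprolinate catalysts are at their best with methine C–H bonds in alkanes that would not dissolve 8. The dihydrofuran ring closes by 1,5-insertion (C3, C3a, C7a, O1, C2), the only closure within reach, since an oxonium ylide at O1 would need a four-membered ring and the C7 methoxy group cannot span the meta distance. C2 is fixed by the chiral pocket of the four carboxylate ligands, which admits only one of the two enantiotopic benzylic hydrogens, while C3 is first formed cis (9) under the same kinetic control and is then enolised by DBU and reprotonated under thermodynamic control, the C2 aryl group making trans 10 the more stable epimer. The step needs chemoselectivity for C–H insertion over cyclopropanation, dipolar cycloaddition and carbene dimerisation, and this is secured by the electron-poor, trans-1,2-disubstituted acrylate, a mismatched partner for a bulky electrophilic carbene, together with slow addition at high dilution. As the para acrylate makes O1 a better leaving group, DBU is kept substoichiometric and is removed on silica as soon as 9 is consumed, so that E1cB cleavage of C2–O1, which would scramble C2, stays out of play.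

Step 6
Reactants: 10 ethyl (2S,3S)-2-(3,4-dimethoxyphenyl)-7-methoxy-5-[(E)-3-methoxy-3-oxoprop-1-enyl]-2,3-dihydrobenzofuran-3-carboxylate
Product: 11 hierochin B, (E)-3-[(2S,3R)-2-(3,4-dimethoxyphenyl)-3-(hydroxymethyl)-7-methoxy-2,3-dihydrobenzofuran-5-yl]prop-2-en-1-ol
Conditions: i-Bu2AlH (6 equiv), CH2Cl2, −78 → −20 °C; aq potassium sodium tartrate
Reagents that add atoms: none
Why: Hydride reduction of both esters with i-Bu2AlH, an electrophilic hydride that takes cinnamates by 1,2-addition to cinnamyl alcohols without touching the double bond and, being non-basic in the cold, carries the C3 ester through hemiacetal and aldehyde to CH2OH without enolisation, so that C2 and C3 keep their configuration and only the descriptor at C3 changes from S to R.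

Compound list
1 | 5-iodovanillin (4-hydroxy-3-iodo-5-methoxybenzaldehyde) | O=Cc1cc(I)c(O)c(OC)c1 | starting material
2 | 3,4-dimethoxybenzyl chloride | COc1ccc(CCl)cc1OC | starting material
3 | 4-[(3,4-dimethoxybenzyl)oxy]-3-iodo-5-methoxybenzaldehyde | O=Cc1cc(I)c(OCc2ccc(OC)c(OC)c2)c(OC)c1 | intermediate
4 | methyl (triphenylphosphoranylidene)acetate | COC(=O)C=P(c1ccccc1)(c1ccccc1)c1ccccc1 | starting material
5 | methyl (E)-3-{4-[(3,4-dimethoxybenzyl)oxy]-3-iodo-5-methoxyphenyl}acrylate | COC(=O)/C=C/c1cc(I)c(OCc2ccc(OC)c(OC)c2)c(OC)c1 | intermediate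
6 | (2-ethoxy-2-oxoethyl)zinc bromide | CCOC(=O)C[Zn]Br | starting material
7 | ethyl 2-{2-[(3,4-dimethoxybenzyl)oxy]-3-methoxy-5-[(E)-3-methoxy-3-oxoprop-1-enyl]phenyl}acetate | CCOC(=O)Cc1cc(/C=C/C(=O)OC)cc(OC)c1OCc1ccc(OC)c(OC)c1 | intermediate
8 | ethyl 2-diazo-2-{2-[(3,4-dimethoxybenzyl)oxy]-3-methoxy-5-[(E)-3-methoxy-3-oxoprop-1-enyl]phenyl}acetate | CCOC(=O)C(=[N+]=[N-])c1cc(/C=C/C(=O)OC)cc(OC)c1OCc1ccc(OC)c(OC)c1 | intermediate
9 | ethyl (2S,3R)-2-(3,4-dimethoxyphenyl)-7-methoxy-5-[(E)-3-methoxy-3-oxoprop-1-enyl]-2,3-dihydrobenzofuran-3-carboxylate (cis, not isolated) | COc1ccc([C@H]2Oc3c(OC)cc(/C=C/C(=O)OC)cc3[C@H]2C(=O)OCC)cc1OC | intermediate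
10 | ethyl (2S,3S)-2-(3,4-dimethoxyphenyl)-7-methoxy-5-[(E)-3-methoxy-3-oxoprop-1-enyl]-2,3-dihydrobenzofuran-3-carboxylate (trans) | COc1ccc([C@H]2Oc3c(OC)cc(/C=C/C(=O)OC)cc3[C@@H]2C(=O)OCC)cc1OC | intermediate
11 | hierochin B, (E)-3-[(2S,3R)-2-(3,4-dimethoxyphenyl)-3-(hydroxymethyl)-7-methoxy-2,3-dihydrobenzofuran-5-yl]prop-2-en-1-ol | COc1ccc([C@H]2Oc3c(OC)cc(/C=C/CO)cc3[C@@H]2CO)cc1OC | target

Total step count: 6
Longest linear sequence: 6 steps (1 → 3 → 5 → 7 → 8 → 10 → 11)

Steps most likely to fail

Step 5. The very electron-rich ring B may push the insertion towards stepwise hydride transfer. That would loosen the hold of the ligands on the transition state and lower the enantioselectivity. Overlong contact with base may also open the C2–O1 bond and erode C2. A small shortfall in optical purity could be made good by recrystallising 10.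

The fallback sets out from 5 and comes back at 11. It shares stereocontrol between a covalently bound auxiliary and the catalyst, so that unwanted stereoisomers become separable diastereomers and no base treatment is needed.
- Commercial (S)-2-hydroxy-1-(pyrrolidin-1-yl)propan-1-one is acylated with bromoacetyl bromide (pyridine, CH2Cl2, 0 °C) to the lactamide bromoacetate F1.
- Zn in THF converts this into the zinc reagent F2, which is coupled with 5 under the conditions of step 3 to give the lactamide arylacetate F3.
- Diazo transfer as in step 4 gives the lactamide diazo ester F4.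
- Rh2(DOSP)4 (dirhodium tetrakis[N-(4-dodecylphenylsulfonyl)prolinate], whichever enantiomer matches the auxiliary in leading to the 2S series) in CH2Cl2 at rt should give the trans-(2S,3S) lactamide ester F5 directly. This pairing of auxiliary and catalyst is known for closely related 7-methoxy-2-(3,4-dimethoxyphenyl)dihydrobenzofurans.
- Minor diastereomers are removed by chromatography or crystallisation, and i-Bu2AlH as in step 6 then reduces both esters of F5 to 11 and releases the water-soluble auxiliary.

Step 3. Transmetalation and reductive elimination may be slow at an arylpalladium centre crowded by the ortho benzyloxy group, so that protodeiodination or Heck-type self-coupling with the cinnamate takes over.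

The fallback sets out from 5 and comes back at 7. It replaces the zinc enolate by a soft, stabilised carbanion under copper catalysis.
- A Hurtley-type arylation of diethyl malonate (CuI, 2-picolinic acid, Cs2CO3, dioxane, rt → 60 °C) should give the diethyl arylmalonate F6.
- Krapcho dealkoxycarbonylation (LiCl, H2O, DMSO, 130 °C) then removes one ester group to give 7.

Step 4. Deprotonation of the crowded methylene may be sluggish. Over a long reaction time the azide or the diazo product may then add as a dipole to the cinnamate of a second molecule.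

The fallback sets out from 5, comes back at 8 and bypasses 7. The diazo carbon is brought in ready-made by palladium-catalysed C–H arylation of ethyl diazoacetate with the aryl iodide (Pd(PPh3)4, Ag2CO3, Et3N, toluene, rt). This is a known coupling of aryl iodides that keeps the N2 group and runs in a short time at room temperature.

Further compounds
F1 | step 5 | (S)-1-oxo-1-(pyrrolidin-1-yl)propan-2-yl bromoacetate | C[C@H](OC(=O)CBr)C(=O)N1CCCC1
F2 | step 5 | bromo{2-oxo-2-[(S)-1-oxo-1-(pyrrolidin-1-yl)propan-2-yloxy]ethyl}zinc | C[C@H](OC(=O)C[Zn]Br)C(=O)N1CCCC1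
F3 | step 5 | (S)-1-oxo-1-(pyrrolidin-1-yl)propan-2-yl 2-{2-[(3,4-dimethoxybenzyl)oxy]-3-methoxy-5-[(E)-3-methoxy-3-oxoprop-1-enyl]phenyl}acetate | C[C@H](OC(=O)Cc1cc(/C=C/C(=O)OC)cc(OC)c1OCc1ccc(OC)c(OC)c1)C(=O)N1CCCC1
F4 | step 5 | (S)-1-oxo-1-(pyrrolidin-1-yl)propan-2-yl 2-diazo-2-{2-[(3,4-dimethoxybenzyl)oxy]-3-methoxy-5-[(E)-3-methoxy-3-oxoprop-1-enyl]phenyl}acetate | C[C@H](OC(=O)C(=[N+]=[N-])c1cc(/C=C/C(=O)OC)cc(OC)c1OCc1ccc(OC)c(OC)c1)C(=O)N1CCCC1
F5 | step 5 | (S)-1-oxo-1-(pyrrolidin-1-yl)propan-2-yl (2S,3S)-2-(3,4-dimethoxyphenyl)-7-methoxy-5-[(E)-3-methoxy-3-oxoprop-1-enyl]-2,3-dihydrobenzofuran-3-carboxylate | COc1ccc([C@H]2Oc3c(OC)cc(/C=C/C(=O)OC)cc3[C@@H]2C(=O)O[C@@H](C)C(=O)N4CCCC4)cc1OC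
F6 | step 3 | diethyl 2-{2-[(3,4-dimethoxybenzyl)oxy]-3-methoxy-5-[(E)-3-methoxy-3-oxoprop-1-enyl]phenyl}malonate | CCOC(=O)C(C(=O)OCC)c1cc(/C=C/C(=O)OC)cc(OC)c1OCc1ccc(OC)c(OC)c1
F0 | step 4 | none | none
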